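The decalin is opened (labdane numbering) at C4–C5 and C9–C10, which leads back to an acyclic (6E,10E)-dienyl α-methyl β-keto ester. One oxidative free-radical bicyclization with Mn(OAc)3/Cu(OAc)2 closes ring A at C4–C5 and ring B at C9–C10. It sets C4, C5, C9 and C10 in relative terms and delivers the C3 ketone, the axial C19 ester and the C8(17) methylene. It exploits the C3/C4/C19 1,3-dicarbonyl unit beside the isoprenoid methyl pattern at C10 and C8. The precursor carries a C13 methyl ketone in place of the side-chain alkene, so the cascade stops after two rings. A ketoreductase then selects the enantiomer while setting C3.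

Key step: step 6

Remark: 10 and 12 are racemates whose SMILES show the enantiomer that is carried on. The absolute configuration is fixed in step 8.

Step 1
Reactants: 1 ethyl 2-methyl-3-oxobutanoate; 2 2-(trimethylsilyl)ethanol
Product: 3 2-(trimethylsilyl)ethyl 2-methyl-3-oxobutanoate
Conditions: DMAP (0.3 equiv), toluene, reflux, EtOH distilled off
Reagents that add atoms: none
Why: DMAP-catalysed transesterification of a β-keto ester is driven by removal of ethanol and installs a fluoride-labile ester, because the axial C19 ester of the later decalin cannot be saponified beside the C3 acetate.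

Step 2
Reactants: 4 (E)-geranylacetone
Product: 5 2-[(3E)-4,8-dimethylnona-3,7-dien-1-yl]-2-methyl-1,3-dioxolane
Conditions: ethylene glycol, pyridinium p-toluenesulfonate (cat.), toluene, reflux, azeotropic removal of water
Reagents that add atoms: ethylene glycol OCCO
Why: Acid-catalysed ketalisation masks the future C13 ketone against the strongly basic dianion of step 5, and the mild acid should leave the trisubstituted alkenes in place.

Step 3
Reactants: 5 dioxolane of (E)-geranylacetone
Product: 6 (2E,6E)-2,6-dimethyl-9-(2-methyl-1,3-dioxolan-2-yl)nona-2,6-dien-1-ol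
Conditions: SeO2 (0.1 equiv), t-BuOOH, salicylic acid (cat.), CH2Cl2, 0 to 25 °C
Reagents that add atoms: tert-butyl hydroperoxide CC(C)(C)OO
Why: SeO2 allylic oxidation (ene reaction, then [2,3]-sigmatropic shift) prefers the more electron-rich terminal isopropylidene group and its E-methyl group, which fixes the E geometry of the future C5=C10 alkene.

Step 4
Reactants: 6 (2E,6E)-allylic alcohol
Product: 7 2-[(3E,7E)-9-bromo-4,8-dimethylnona-3,7-dien-1-yl]-2-methyl-1,3-dioxolane
Conditions: CBr4, PPh3, CH2Cl2, −20 to 0 °C
Reagents that add atoms: carbon tetrabromide BrC(Br)(Br)Br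
Why: The Appel reaction replaces the primary allylic hydroxyl by SN2 attack of bromide on the alkoxyphosphonium ion under neutral conditions, so neither allylic transposition nor ketal loss is expected.

Step 5
Reactants: 3 2-(trimethylsilyl)ethyl 2-methyl-3-oxobutanoate; 7 allylic bromide
Product: 9 2-(trimethylsilyl)ethyl (6E,10E)-2,6,10-trimethyl-3,14-dioxopentadeca-6,10-dienoate, via dioxolane-protected keto ester 8 (not isolated)
Conditions: 3, NaH, THF, 0 °C; n-BuLi, 0 °C; 7, 0 °C; then 1 M aq HCl, THF, 25 °C
Reagents that add atoms: water O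
Why: In this γ-alkylation of a β-keto ester dianion the more basic terminal carbanion displaces the allylic bromide by SN2 to form C1–C2, the acidic work-up then hydrolyses the dioxolane, and the epimer mixture at C4 does not matter because C4 becomes planar in step 6.

Step 6
Reactants: 9 acyclic dienyl α-methyl β-keto ester
Product: 10 racemic 2-(trimethylsilyl)ethyl 3,13-dioxo-14,15-dinorlabd-8(17)-en-19-oate
Conditions: Mn(OAc)3·2H2O (2.2 equiv), Cu(OAc)2·H2O (1 equiv), degassed AcOH (0.05 M), 25–40 °C
Reagents that add atoms: none
Why: Mn(OAc)3 oxidises its enolate of the β-keto ester by one electron to the electrophilic C4 radical, which adds 6-endo-trig to C5 of the C5=C10 alkene (ring A, C4–C5 bond); the tertiary C10 radical then adds 6-endo-trig to C9 of the C8=C9 alkene (ring B, C9–C10 bond), and Cu(OAc)2 traps the tertiary C8 radical as an alkyl complex of trivalent copper that loses a C17 hydrogen by syn β-elimination, the monovalent copper being reoxidised by the second equivalent of Mn(OAc)3. The closest known reaction type is the Mn(OAc)3/Cu(OAc)2 oxidative free-radical polyene cyclization of α-alkyl β-keto esters. Both closures should pass through a chair–chair array, so the E geometry of C5=C10 becomes the trans ring fusion (C5–H anti to C20) and the E geometry of C8=C9 places the C9 side chain equatorial with C9–H anti to C20. At C4 the flat ester should take the axial site facing C20 and the methyl group the equatorial site, because this keeps the developing 1,3-diaxial contact smallest. The step needs 6-endo over 5-exo closure, which the methyl groups on C10 and C8 and the ketone inside the forming ring secure; a stop after two rings, which the C13 ketone secures because it is no lasting radical acceptor; and an exocyclic alkene, which the copper-mediated elimination toward the least hindered hydrogen secures. No element controls the absolute sense, so 10 is expected as a racemate.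

Step 7
Reactants: 10 racemic bicyclic diketo ester; 11 triethyl phosphonoacetate
Product: 12 racemic 15-ethyl 19-[2-(trimethylsilyl)ethyl] 3-oxolabda-8(17),13E-diene-15,19-dioate
Conditions: 11 (1.2 equiv), NaH, THF, 0 to 25 °C
Reagents that add atoms: none
Why: The Horner–Wadsworth–Emmons olefination should take the open C13 methyl ketone and spare the C3 ketone flanked by quaternary C4, it favours the E alkene with the larger C12 chain trans to the ester, and the minor Z isomer is removed by chromatography.

Step 8
Reactants: 12 racemic 3-oxo diester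
Product: 13 15-ethyl 19-[2-(trimethylsilyl)ethyl] (3R,4R,5R,9S,10R)-3-hydroxylabda-8(17),13E-diene-15,19-dioate (3α-alcohol, single enantiomer)
Conditions: ketoreductase (NADPH-dependent, (R)-selective, chosen by panel screening), NADP+ (cat.), i-PrOH, K2HPO4/KH2PO4 buffer pH 7, DMSO (10 vol%), 30 °C, stopped near half conversion
Reagents that add atoms: none
Why: This enzymatic ketone reduction (ketoreductase of the short-chain dehydrogenase/reductase class) is run as a kinetic resolution, a mode known for racemic α,α-disubstituted β-keto esters: the enzyme should accept the (4R,5R,9S,10R) enantiomer and deliver hydride to the β face of C3 along the equatorial trajectory to give the axial (3R)-alcohol, and the slow-reacting enantiomer of 12 is removed by chromatography.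

Step 9
Reactants: 13 3α-hydroxy diester
Product: 14 2-(trimethylsilyl)ethyl 3α,15-dihydroxylabda-8(17),13E-dien-19-oate
Conditions: i-Bu2AlH (3.3 equiv), CH2Cl2, −78 °C; aq potassium sodium tartrate work-up
Reagents that add atoms: none
Why: In this ester reduction with i-Bu2AlH the open conjugated ethyl ester is reduced 1,2 to the allylic alcohol with retention of the E geometry, while the axial neopentyl C19 ester is shielded by C20 and the C4 substituents.

Step 10
Reactants: 14 3α,15-diol
Product: 15 2-(trimethylsilyl)ethyl 15-(tert-butyldimethylsilyloxy)-3α-hydroxylabda-8(17),13E-dien-19-oate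
Conditions: TBSCl (1.1 equiv), imidazole, CH2Cl2, 0 °C
Reagents that add atoms: tert-butyldimethylsilyl chloride CC(C)(C)[Si](C)(C)Cl
Why: Silyl ether formation should be selective for the primary allylic alcohol, because the axial C3 hydroxyl next to quaternary C4 reacts far more slowly.

Step 11
Reactants: 15 15-silyl ether
Product: 16 2-(trimethylsilyl)ethyl 3α-acetoxy-15-(tert-butyldimethylsilyloxy)labda-8(17),13E-dien-19-oate
Conditions: Ac2O, DMAP, pyridine, 25–40 °C
Reagents that add atoms: acetic anhydride CC(=O)OC(C)=O
Why: DMAP-catalysed acylation esterifies the hindered axial alcohol at oxygen, so the configuration at C3 is retained.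

Step 12
Reactants: 16 fully protected acetate
Product: 17 3α-acetoxy-15-hydroxylabda-8(17),13E-dien-19-oic acid (target)
Conditions: n-Bu4NF (4 equiv), THF, 25 °C; AcOH quench
Reagents that add atoms: none
Why: In this fluoride-induced desilylation attack at silicon cleaves the silyl ether and fragments the 2-(trimethylsilyl)ethyl ester by β-elimination, which needs no attack at the hindered C19 carbonyl and should spare the hindered acetate, which lies trans-diaxial to the carboxylate.

Compound list
1 | ethyl 2-methyl-3-oxobutanoate | CCOC(=O)C(C)C(C)=O | starting material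
2 | 2-(trimethylsilyl)ethanol | C[Si](C)(C)CCO | starting material
3 | 2-(trimethylsilyl)ethyl 2-methyl-3-oxobutanoate | CC(=O)C(C)C(=O)OCC[Si](C)(C)C | intermediate
4 | (E)-geranylacetone | CC(=O)CC/C=C(\C)CCC=C(C)C | starting material
5 | 2-[(3E)-4,8-dimethylnona-3,7-dien-1-yl]-2-methyl-1,3-dioxolane | CC1(CC/C=C(\C)CCC=C(C)C)OCCO1 | intermediate
6 | (2E,6E)-2,6-dimethyl-9-(2-methyl-1,3-dioxolan-2-yl)nona-2,6-dien-1-ol | CC1(CC/C=C(\C)CC/C=C(\C)CO)OCCO1 | intermediate
7 | 2-[(3E,7E)-9-bromo-4,8-dimethylnona-3,7-dien-1-yl]-2-methyl-1,3-dioxolane | CC1(CC/C=C(\C)CC/C=C(\C)CBr)OCCO1 | intermediate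
8 | 2-(trimethylsilyl)ethyl (6E,10E)-2,6,10-trimethyl-13-(2-methyl-1,3-dioxolan-2-yl)-3-oxotrideca-6,10-dienoate (C2 epimers) | CC1(CC/C=C(\C)CC/C=C(\C)CCC(=O)C(C)C(=O)OCC[Si](C)(C)C)OCCO1 | intermediate
9 | 2-(trimethylsilyl)ethyl (6E,10E)-2,6,10-trimethyl-3,14-dioxopentadeca-6,10-dienoate (C2 epimers) | CC(=O)CC/C=C(\C)CC/C=C(\C)CCC(=O)C(C)C(=O)OCC[Si](C)(C)C | intermediate
10 | racemic 2-(trimethylsilyl)ethyl 3,13-dioxo-14,15-dinorlabd-8(17)-en-19-oate (enantiomer carried on is shown) | C=C1CC[C@@H]2[C@](C)(CCC(=O)[C@]2(C)C(=O)OCC[Si](C)(C)C)[C@H]1CCC(C)=O | intermediate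
11 | triethyl phosphonoacetate | CCOC(=O)CP(=O)(OCC)OCC | starting material
12 | racemic 15-ethyl 19-[2-(trimethylsilyl)ethyl] 3-oxolabda-8(17),13E-diene-15,19-dioate (enantiomer carried on is shown) | C=C1CC[C@@H]2[C@](C)(CCC(=O)[C@]2(C)C(=O)OCC[Si](C)(C)C)[C@H]1CC/C(C)=C/C(=O)OCC | intermediate
13 | 15-ethyl 19-[2-(trimethylsilyl)ethyl] 3α-hydroxylabda-8(17),13E-diene-15,19-dioate | C=C1CC[C@@H]2[C@](C)(CC[C@@H](O)[C@]2(C)C(=O)OCC[Si](C)(C)C)[C@H]1CC/C(C)=C/C(=O)OCC | intermediate
14 | 2-(trimethylsilyl)ethyl 3α,15-dihydroxylabda-8(17),13E-dien-19-oate | C=C1CC[C@@H]2[C@](C)(CC[C@@H](O)[C@]2(C)C(=O)OCC[Si](C)(C)C)[C@H]1CC/C(C)=C/CO | intermediate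
15 | 2-(trimethylsilyl)ethyl 15-(tert-butyldimethylsilyloxy)-3α-hydroxylabda-8(17),13E-dien-19-oate | C=C1CC[C@@H]2[C@](C)(CC[C@@H](O)[C@]2(C)C(=O)OCC[Si](C)(C)C)[C@H]1CC/C(C)=C/CO[Si](C)(C)C(C)(C)C | intermediate
16 | 2-(trimethylsilyl)ethyl 3α-acetoxy-15-(tert-butyldimethylsilyloxy)labda-8(17),13E-dien-19-oate | C=C1CC[C@@H]2[C@](C)(CC[C@@H](OC(C)=O)[C@]2(C)C(=O)OCC[Si](C)(C)C)[C@H]1CC/C(C)=C/CO[Si](C)(C)C(C)(C)C | intermediate
17 | 3α-acetoxy-15-hydroxylabda-8(17),13E-dien-19-oic acid, (3R,4R,5R,9S,10R) | C=C1CC[C@@H]2[C@](C)(CC[C@@H](OC(C)=O)[C@]2(C)C(=O)O)[C@H]1CC/C(C)=C/CO | target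

Total step count: 12. Longest linear sequence: 11 (steps 2 to 12, from 4).

Steps most likely to fail

Step 6. The monocyclic C10 radical may be oxidised before ring B closes, 5-exo closure may leak in, or the final elimination may lose its regiocontrol. The fallback replaces the oxidative termination by a phenylselanyl group-transfer chain and sets out from 9. NaH and PhSeCl in THF give the α-phenylselanyl β-keto ester F1. Irradiation in benzene runs the same two 6-endo closures and ends by selenium transfer to C8, which gives the bicyclic tertiary selenide F2. H2O2 and pyridine in CH2Cl2 then eliminate the selenoxide toward the freely rotating C17 methyl group, and the fallback comes back to the route at 10.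

Step 8. The hindered, very lipophilic ketone may not be accepted by any enzyme of the panel, or the two enantiomers may be poorly discriminated. The fallback separates the reduction from the resolution and sets out from 12. LiBH(s-Bu)3 in THF at −78 °C reduces the racemate from the equatorial side to racemic 13, and steps 9 to 12 are run in the racemic series. The racemic acid is resolved by crystallisation of its 1-phenylethylammonium salt F3, using the amine enantiomer whose salt with the drawn acid is less soluble. Dilute acid releases the acid, and the fallback comes back to the route at 17.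

Step 7. Poor E/Z discrimination at a methyl ketone or competing enolisation may erode geometry and conversion. The fallback is a stereospecific Horner–Wittig sequence and sets out from 10.
- 2-(Diphenylphosphoryl)ethanol and TBSCl give the silyl-protected phosphine oxide F4.
- Its lithio derivative (n-BuLi, THF, −78 °C) adds to the C13 ketone.
- The diastereomeric adducts are separated, and the (13R*,14R*) β-hydroxy phosphine oxide F5 is kept.
- NaH in DMF eliminates it in a syn sense to the geometrically pure 3-oxo 15-silyl ether F6.
- Reduction of F6 under the conditions of step 8 comes back to the route at 15, so steps 9 and 10 are no longer needed.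

Further compounds
F1 | step 6 | 2-(trimethylsilyl)ethyl (6E,10E)-2,6,10-trimethyl-3,14-dioxo-2-(phenylselanyl)pentadeca-6,10-dienoate | CC(=O)CC/C=C(\C)CC/C=C(\C)CCC(=O)C(C)([Se]c1ccccc1)C(=O)OCC[Si](C)(C)C
F2 | step 6 | racemic 2-(trimethylsilyl)ethyl 3,13-dioxo-8-(phenylselanyl)-14,15-dinorlabdan-19-oate (C8 epimers) | CC1([Se]c3ccccc3)CC[C@@H]2[C@](C)(CCC(=O)[C@]2(C)C(=O)OCC[Si](C)(C)C)[C@H]1CCC(C)=O
F3 | step 8 | 1-phenylethylammonium salt of 17 (amine stereochemistry not shown) | C=C1CC[C@@H]2[C@](C)(CC[C@@H](OC(C)=O)[C@]2(C)C(=O)[O-])[C@H]1CC/C(C)=C/CO.CC([NH3+])c1ccccc1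
F4 | step 7 | [2-(tert-butyldimethylsilyloxy)ethyl]diphenylphosphine oxide | CC(C)(C)[Si](C)(C)OCCP(=O)(c1ccccc1)c1ccccc1
F5 | step 7 | racemic 2-(trimethylsilyl)ethyl 15-(tert-butyldimethylsilyloxy)-14-(diphenylphosphoryl)-13-hydroxy-3-oxolabd-8(17)-en-19-oate, (13R*,14R*) pair | C=C1CC[C@@H]2[C@](C)(CCC(=O)[C@]2(C)C(=O)OCC[Si](C)(C)C)[C@H]1CCC(C)(O)C(CO[Si](C)(C)C(C)(C)C)P(=O)(c3ccccc3)c4ccccc4
F6 | step 7 | racemic 2-(trimethylsilyl)ethyl 15-(tert-butyldimethylsilyloxy)-3-oxolabda-8(17),13E-dien-19-oate | C=C1CC[C@@H]2[C@](C)(CCC(=O)[C@]2(C)C(=O)OCC[Si](C)(C)C)[C@H]1CC/C(C)=C/CO[Si](C)(C)C(C)(C)C
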